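**Retrosynthetic overview**

1. Numbering used here (longipinane type): C1 ketone, C2 its CH2, C3 the CH(CH3) carbon (methyl = C12), cyclobutane C4–C5–C11–C10, C6 the CMe2 carbon, C7 and C9 the angeloyloxy carbons, C8 the CH2 between them, C10 the methyl-bearing quaternary carbon. The target comes from the 7,9-diol by double angeloylation, done last.
2. Six-membered ring: C2–C3 (together with C2–C12) by an intramolecular diazoketone/vinyl [2+1] cycloaddition on a bicyclo[4.1.1]octane, followed by strain-releasing reductive opening of the C2–C12 cyclopropane bond to unveil the C3 methyl group. The enabling feature is the C1(=O)–C2H2–C3H(CH3) bridge between the two one-carbon bridges C11 and C4 of the cyclobutane (a 3-methylcyclohexanone), whose acyl and vinyl precursors are held 1,3-diaxial on the cyclobutane face opposite the C6–C9 bridge.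
3. trans-7,9-Diol: from a bridged cycloheptenone by ligand-controlled copper borylation/oxidation (C9), then hydroxyl-directed 1,3-anti reduction (C7).
4. Seven-membered ring: strain-release radical (4+3) annulation of a bicyclo[1.1.0]butane-2,4-diester (central bond = C10–C5) with a bromo β-ethoxy enone that carries C6–C9.
5. Cyclobutane: stored as the bicyclobutane, made from propyne by two carbene transfers, the first enantioselective. Ring order: cyclopropene, bicyclobutane, cyclobutane with seven-membered ring, six-membered ring (with a transient cyclopropane).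

Key step: step 13

Remark and assumption: bicyclic intermediates are numbered as bicyclo[4.1.1]octanes (C1 = methyl-bearing bridgehead, C2–C5 = four-carbon bridge, C6 = other bridgehead, C7 and C8 = one-carbon bridges; these correspond to C10, C9–C6, C5, C11 and C4 of the target). It is assumed that substituents on C7 and C8 prefer the orientation anti to the four-carbon bridge; both centres are α to carbonyl groups at the ester stage and could be equilibrated with base if an epimer forms.

**Route**

Step 1
Reactants: 1 propyne; 2 ethyl diazoacetate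
Product: 3 ethyl (1S)-2-methylcycloprop-2-ene-1-carboxylate
Conditions: Rh2(OAc)(DPTI)3 [DPTI = 4,5-diphenyl-1-triflylimidazolidin-2-onate, antipode chosen for the 1S product] (0.5 mol%), propyne (5 equiv), CH2Cl2, 0 °C, slow addition of 2
Reagents that add atoms: none
Why: Rhodium-carbenoid [2+1] cycloaddition to the terminal alkyne (catalytic enantioselective cyclopropenation) should give the cyclopropene, the chiral ligand sphere setting C1, which is the source of the absolute configuration of the whole cyclobutane core.

Step 2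
Reactants: 3 ethyl (1S)-2-methylcycloprop-2-ene-1-carboxylate; 4 tert-butyl diazoacetate
Product: 5 2-tert-butyl 4-ethyl 1-methylbicyclo[1.1.0]butane-2,4-dicarboxylate (both esters exo)
Conditions: CuOTf·0.5C6H6 (5 mol%), CH2Cl2, 0 °C to rt, 4 added over 8 h
Reagents that add atoms: none
Why: Copper-carbenoid cyclopropanation of the strained cyclopropene double bond (second carbene transfer, the classical route from alkynes to bicyclobutane-2,4-diesters) should occur on the face anti to the C1 ester, which fixes the sense of the bicyclobutane, with the new ester in the less crowded exo position.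

Step 3
Reactants: 6 2-bromo-2-methylpropanoyl bromide; 7 ethyl vinyl ether
Product: 8 (E)-4-bromo-1-ethoxy-4-methylpent-1-en-3-one
Conditions: pyridine (1.1 equiv), CH2Cl2, 0 °C to rt
Reagents that add atoms: none
Why: Electrophilic C-acylation of the enol ether followed by loss of HBr (β-alkoxyvinyl ketone synthesis) should give the conjugated (E) enone, the more stable isomer.

Step 4
Reactants: 5 2-tert-butyl 4-ethyl 1-methylbicyclo[1.1.0]butane-2,4-dicarboxylate; 8 (E)-4-bromo-1-ethoxy-4-methylpent-1-en-3-one
Product: 9 7-tert-butyl 8-ethyl 2-ethoxy-1,5,5-trimethyl-4-oxobicyclo[4.1.1]octane-7,8-dicarboxylate (both esters anti to the C2–C5 bridge; both C2 epimers)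
Conditions: fac-Ir(ppy)3 (1 mol%), Hantzsch ester (1.5 equiv), 2,6-lutidine (1.5 equiv), MeCN, 450 nm LEDs, rt, 8 (1.5 equiv) added over 6 h
Reagents that add atoms: none
Why: Proposed new method: reductive radical (4+3) annulation, in which the excited iridium photocatalyst reduces 8 to the electrophilic tertiary α-keto radical, which should attack the hydrogen-bearing bridgehead of 5 from the rear of the strained central bond (inversion, giving the more stable tertiary cyclobutyl radical); this radical closes 7-endo onto the β-ethoxy carbon of the tethered enone, necessarily on the face that carries the tether, and the resulting α-keto radical takes hydrogen from the Hantzsch ester; the closest known reaction types are radical and atom-transfer additions across the central bond of bicyclobutanes and propellanes and photoredox Giese reactions of α-bromo ketones; rear-side attack puts the new four-carbon bridge on the face opposite the two exo esters, and the ethoxy-bearing centre, formed unselectively, is erased in step 5.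

Step 5
Reactants: 9 7-tert-butyl 8-ethyl 2-ethoxy-1,5,5-trimethyl-4-oxobicyclo[4.1.1]octane-7,8-dicarboxylate
Product: 10 7-tert-butyl 8-ethyl 1,5,5-trimethyl-4-oxobicyclo[4.1.1]oct-2-ene-7,8-dicarboxylate (esters anti)
Conditions: DBU (2 equiv), toluene, 80 °C
Reagents that add atoms: none
Why: E1cB elimination of ethanol from the β-alkoxy ketone should give the conjugated enone and merge both C2 epimers, the non-nucleophilic amidine leaving both esters untouched.

Step 6
Reactants: 10 7-tert-butyl 8-ethyl 1,5,5-trimethyl-4-oxobicyclo[4.1.1]oct-2-ene-7,8-dicarboxylate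
Product: 12 7-tert-butyl 8-ethyl 2-hydroxy-1,5,5-trimethyl-4-oxobicyclo[4.1.1]octane-7,8-dicarboxylate (2-OH turned toward C7), via C2-pinacolboryl ketone 11 (not isolated)
Conditions: CuCl (5 mol%), 2,3-bis(tert-butylmethylphosphino)quinoxaline (antipode chosen for the drawn C2 configuration, 6 mol%), NaOtBu (10 mol%), B2pin2 (1.2 equiv), MeOH (2 equiv), THF, rt; then 30% H2O2, pH 7 phosphate buffer, 0 °C
Reagents that add atoms: hydrogen peroxide, OO
Why: Copper-boryl conjugate addition (catalytic asymmetric β-borylation of a cyclic enone) and stereoretentive C–B oxidation should set C2 (C9 of the target) under ligand control, because the enone is locally mirror-symmetric and the two ester bridges differ only remotely.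

Step 7
Reactants: 12 7-tert-butyl 8-ethyl 2-hydroxy-1,5,5-trimethyl-4-oxobicyclo[4.1.1]octane-7,8-dicarboxylate
Product: 13 7-tert-butyl 8-ethyl 2,4-dihydroxy-1,5,5-trimethylbicyclo[4.1.1]octane-7,8-dicarboxylate (2,4-trans: 2-OH toward C7, 4-OH toward C8)
Conditions: Me4NBH(OAc)3 (5 equiv), MeCN/AcOH 1:1, −25 °C
Reagents that add atoms: none
Why: Evans–Saksena reduction, in which the acetoxyborohydride bound to the C2 hydroxyl delivers hydride intramolecularly to the same face of the C4 ketone, should give the 1,3-anti (trans) diol and set C4 (C7 of the target) without touching the esters.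

Step 8
Reactants: 13 7-tert-butyl 8-ethyl 2,4-dihydroxy-1,5,5-trimethylbicyclo[4.1.1]octane-7,8-dicarboxylate
Product: 14 7-tert-butyl 8-ethyl 2,4-bis(tert-butyldimethylsilyloxy)-1,5,5-trimethylbicyclo[4.1.1]octane-7,8-dicarboxylate
Conditions: TBSOTf (2.6 equiv), 2,6-lutidine (4 equiv), CH2Cl2, 0 °C to rt
Reagents that add atoms: tert-butyldimethylsilyl triflate, CC(C)(C)[Si](C)(C)OS(=O)(=O)C(F)(F)F
Why: Silylation with the silyl triflate should protect both hindered carbinols for the hydride, ylide, carbenoid and dissolving-metal steps that follow.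

Step 9
Reactants: 14 7-tert-butyl 8-ethyl 2,4-bis(tert-butyldimethylsilyloxy)-1,5,5-trimethylbicyclo[4.1.1]octane-7,8-dicarboxylate
Product: 15 tert-butyl 2,4-bis(tert-butyldimethylsilyloxy)-8-formyl-1,5,5-trimethylbicyclo[4.1.1]octane-7-carboxylate
Conditions: iBu2AlH (1.1 equiv), toluene, −78 °C; aqueous KNaC4H4O6
Reagents that add atoms: none
Why: Low-temperature aluminium hydride half-reduction should stop at the tetrahedral aluminate of the ethyl ester and give the aldehyde on work-up, the tert-butyl ester being too hindered to react.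

Step 10
Reactants: 15 tert-butyl 2,4-bis(tert-butyldimethylsilyloxy)-8-formyl-1,5,5-trimethylbicyclo[4.1.1]octane-7-carboxylate
Product: 16 tert-butyl 2,4-bis(tert-butyldimethylsilyloxy)-1,5,5-trimethyl-8-vinylbicyclo[4.1.1]octane-7-carboxylate
Conditions: Ph3PCH3Br (1.5 equiv), KN(SiMe3)2 (1.4 equiv), THF, −78 to 0 °C
Reagents that add atoms: methyltriphenylphosphonium bromide, C[P+](c1ccccc1)(c1ccccc1)c1ccccc1.[Br-]
Why: Wittig methylenation at low temperature should convert the aldehyde into the vinyl group before the α-centre (C8) can epimerise.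

Step 11
Reactants: 16 tert-butyl 2,4-bis(tert-butyldimethylsilyloxy)-1,5,5-trimethyl-8-vinylbicyclo[4.1.1]octane-7-carboxylate
Product: 18 2,4-bis(tert-butyldimethylsilyloxy)-1,5,5-trimethyl-8-vinylbicyclo[4.1.1]octane-7-carboxylic acid, via trimethylsilyl ester 17 (not isolated)
Conditions: TMSOTf (2 equiv), 2,6-lutidine (3 equiv), CH2Cl2, 0 °C; then MeOH/H2O
Reagents that add atoms: none
Why: Silyl-triflate-mediated cleavage of the tert-butyl ester (loss of 2-methylpropene) should spare the silyl ethers and the vinyl group, the silyl ester being hydrolysed on work-up.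

Step 12
Reactants: 18 2,4-bis(tert-butyldimethylsilyloxy)-1,5,5-trimethyl-8-vinylbicyclo[4.1.1]octane-7-carboxylic acid
Product: 20 1-[2,4-bis(tert-butyldimethylsilyloxy)-1,5,5-trimethyl-8-vinylbicyclo[4.1.1]octan-7-yl]-2-diazoethan-1-one, via acid chloride 19 (not isolated)
Conditions: 1-chloro-N,N,2-trimethylprop-1-en-1-amine (1.2 equiv), CH2Cl2, 0 °C; then TMSCHN2 (2.2 equiv), MeCN/THF, 0 °C to rt
Reagents that add atoms: (trimethylsilyl)diazomethane, C[Si](C)(C)C=[N+]=[N-]
Why: Neutral acid chloride formation and C-acylation of the silyl diazomethane with desilylation in the flask (Arndt–Eistert-type diazoketone synthesis) should give the diazomethyl ketone without acid that would harm the silyl ethers.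

Step 13
Reactants: 20 1-[2,4-bis(tert-butyldimethylsilyloxy)-1,5,5-trimethyl-8-vinylbicyclo[4.1.1]octan-7-yl]-2-diazoethan-1-one
Product: 21 7,9-bis(tert-butyldimethylsilyloxy)-2,12-cyclolongipinan-1-one (cyclopropane C2–C3–C12, its CH2 on the side of C5)
Conditions: Cu(acac)2 (5 mol%), toluene, 85 °C, slow addition of 20 (final 0.005 M)
Reagents that add atoms: none
Why: The copper carbenoid formed from the diazoketone by loss of dinitrogen should add across the vinyl group in a concerted [2+1] cycloaddition, forming C2–C3 (closing the six-membered ring in a 6-exo sense with respect to the carbenoid chain) and C2–C12 (closing the cyclopropane); the closest known reaction type is the copper-catalysed intramolecular cyclopropanation of ε,ζ-unsaturated diazomethyl ketones to bicyclo[4.1.0]heptan-2-ones. The bicyclo[4.1.1]octane holds the C7 acyl and C8 vinyl groups (bicyclic numbering) 1,3-diaxial on the cyclobutane face opposite the four-carbon bridge, so the reacting centres are pre-organised and the added ring strain is paid for by the loss of dinitrogen. C2 and C3 are formed cis on the cyclopropane by the suprafacial addition, and the configuration at C3 should follow from the vinyl rotamer that turns its CH2 terminus away from the C10 methyl group and toward the hydrogen-bearing C5, which later places the C3 methyl anti to the C10 methyl. The step needs cyclopropanation to win over Wolff rearrangement and over C–H insertion into the nearby C10 methyl group; a copper catalyst (poor at C–H insertion), the absence of any other alkene and the proximity of the vinyl group should secure this.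

Step 14
Reactants: 21 7,9-bis(tert-butyldimethylsilyloxy)-2,12-cyclolongipinan-1-one
Product: 22 7,9-bis(tert-butyldimethylsilyloxy)longipinan-1-one
Conditions: Li (2.2 equiv), NH3(l)/THF, t-BuOH (1 equiv), −78 °C; then solid NH4Cl
Reagents that add atoms: none
Why: Dissolving-metal reductive cleavage of the conjugated cyclopropyl ketone should break the exocyclic C2–C12 bond, the one that overlaps best with the carbonyl π system, so that strain release turns the cyclopropane CH2 into the C3 methyl group with C3 unchanged.

Step 15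
Reactants: 22 7,9-bis(tert-butyldimethylsilyloxy)longipinan-1-one
Product: 23 7,9-dihydroxylongipinan-1-one
Conditions: HF·pyridine, THF, 0 °C to rt
Reagents that add atoms: none
Why: Fluoride-induced desilylation should free both carbinols without affecting the ketone or any stereocentre.

Step 16
Reactants: 23 7,9-dihydroxylongipinan-1-one; 24 angelic acid
Product: 25 7,9-bis(angeloyloxy)longipinan-1-one (target)
Conditions: 24 (4 equiv), 2,4,6-trichlorobenzoyl chloride (4 equiv), Et3N (8 equiv), toluene, rt; then 23, 80 °C
Reagents that add atoms: none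
Why: Yamaguchi-type mixed-anhydride esterification without a nucleophilic catalyst should acylate both hindered secondary alcohols while preserving the (Z) geometry of the angelate.

**Compound list**

1 | propyne | CC#C | starting material
2 | ethyl diazoacetate | CCOC(=O)C=[N+]=[N-] | starting material
3 | ethyl (1S)-2-methylcycloprop-2-ene-1-carboxylate | CCOC(=O)[C@@H]1C(C)=C1 | intermediate
4 | tert-butyl diazoacetate | CC(C)(C)OC(=O)C=[N+]=[N-] | starting material
5 | 2-tert-butyl 4-ethyl 1-methylbicyclo[1.1.0]butane-2,4-dicarboxylate (both esters exo) | C[C@@]12[C@@H](C(=O)OCC)[C@@H]1[C@H]2C(=O)OC(C)(C)C | intermediate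
6 | 2-bromo-2-methylpropanoyl bromide | CC(C)(Br)C(=O)Br | starting material
7 | ethyl vinyl ether | CCOC=C | starting material
8 | (E)-4-bromo-1-ethoxy-4-methylpent-1-en-3-one | CCO/C=C/C(=O)C(C)(C)Br | intermediate
9 | 7-tert-butyl 8-ethyl 2-ethoxy-1,5,5-trimethyl-4-oxobicyclo[4.1.1]octane-7,8-dicarboxylate (esters anti to the C2–C5 bridge; C2 epimers) | O=C1CC(OCC)[C@]2(C)[C@@H](C(=O)OCC)[C@@H]([C@H]2C(=O)OC(C)(C)C)C1(C)C | intermediate
10 | 7-tert-butyl 8-ethyl 1,5,5-trimethyl-4-oxobicyclo[4.1.1]oct-2-ene-7,8-dicarboxylate | O=C1C=C[C@]2(C)[C@@H](C(=O)OCC)[C@@H]([C@H]2C(=O)OC(C)(C)C)C1(C)C | intermediate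
11 | 7-tert-butyl 8-ethyl 1,5,5-trimethyl-4-oxo-2-(4,4,5,5-tetramethyl-1,3,2-dioxaborolan-2-yl)bicyclo[4.1.1]octane-7,8-dicarboxylate | O=C1C[C@@H](B3OC(C)(C)C(C)(C)O3)[C@]2(C)[C@@H](C(=O)OCC)[C@@H]([C@H]2C(=O)OC(C)(C)C)C1(C)C | intermediate
12 | 7-tert-butyl 8-ethyl 2-hydroxy-1,5,5-trimethyl-4-oxobicyclo[4.1.1]octane-7,8-dicarboxylate (2-OH toward C7) | O=C1C[C@@H](O)[C@]2(C)[C@@H](C(=O)OCC)[C@@H]([C@H]2C(=O)OC(C)(C)C)C1(C)C | intermediate
13 | 7-tert-butyl 8-ethyl 2,4-dihydroxy-1,5,5-trimethylbicyclo[4.1.1]octane-7,8-dicarboxylate (2,4-trans) | O[C@@H]1C[C@@H](O)[C@]2(C)[C@@H](C(=O)OCC)[C@@H]([C@H]2C(=O)OC(C)(C)C)C1(C)C | intermediate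
14 | 7-tert-butyl 8-ethyl 2,4-bis(tert-butyldimethylsilyloxy)-1,5,5-trimethylbicyclo[4.1.1]octane-7,8-dicarboxylate | CC(C)(C)[Si](C)(C)O[C@@H]1C[C@@H](O[Si](C)(C)C(C)(C)C)[C@]2(C)[C@@H](C(=O)OCC)[C@@H]([C@H]2C(=O)OC(C)(C)C)C1(C)C | intermediate
15 | tert-butyl 2,4-bis(tert-butyldimethylsilyloxy)-8-formyl-1,5,5-trimethylbicyclo[4.1.1]octane-7-carboxylate | CC(C)(C)[Si](C)(C)O[C@@H]1C[C@@H](O[Si](C)(C)C(C)(C)C)[C@]2(C)[C@@H](C=O)[C@@H]([C@H]2C(=O)OC(C)(C)C)C1(C)C | intermediate
16 | tert-butyl 2,4-bis(tert-butyldimethylsilyloxy)-1,5,5-trimethyl-8-vinylbicyclo[4.1.1]octane-7-carboxylate | CC(C)(C)[Si](C)(C)O[C@@H]1C[C@@H](O[Si](C)(C)C(C)(C)C)[C@]2(C)[C@@H](C=C)[C@@H]([C@H]2C(=O)OC(C)(C)C)C1(C)C | intermediate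
17 | trimethylsilyl 2,4-bis(tert-butyldimethylsilyloxy)-1,5,5-trimethyl-8-vinylbicyclo[4.1.1]octane-7-carboxylate | CC(C)(C)[Si](C)(C)O[C@@H]1C[C@@H](O[Si](C)(C)C(C)(C)C)[C@]2(C)[C@@H](C=C)[C@@H]([C@H]2C(=O)O[Si](C)(C)C)C1(C)C | intermediate
18 | 2,4-bis(tert-butyldimethylsilyloxy)-1,5,5-trimethyl-8-vinylbicyclo[4.1.1]octane-7-carboxylic acid | CC(C)(C)[Si](C)(C)O[C@@H]1C[C@@H](O[Si](C)(C)C(C)(C)C)[C@]2(C)[C@@H](C=C)[C@@H]([C@H]2C(=O)O)C1(C)C | intermediate
19 | 2,4-bis(tert-butyldimethylsilyloxy)-1,5,5-trimethyl-8-vinylbicyclo[4.1.1]octane-7-carbonyl chloride | CC(C)(C)[Si](C)(C)O[C@@H]1C[C@@H](O[Si](C)(C)C(C)(C)C)[C@]2(C)[C@@H](C=C)[C@@H]([C@H]2C(=O)Cl)C1(C)C | intermediate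
20 | 1-[2,4-bis(tert-butyldimethylsilyloxy)-1,5,5-trimethyl-8-vinylbicyclo[4.1.1]octan-7-yl]-2-diazoethan-1-one | CC(C)(C)[Si](C)(C)O[C@@H]1C[C@@H](O[Si](C)(C)C(C)(C)C)[C@]2(C)[C@@H](C=C)[C@@H]([C@H]2C(=O)C=[N+]=[N-])C1(C)C | intermediate
21 | 7,9-bis(tert-butyldimethylsilyloxy)-2,12-cyclolongipinan-1-one | CC(C)(C)[Si](C)(C)O[C@@H]1C[C@@H](O[Si](C)(C)C(C)(C)C)[C@]2(C)[C@@H]3[C@@H]([C@H]2C(=O)[C@@H]4[C@H]3C4)C1(C)C | intermediate
22 | 7,9-bis(tert-butyldimethylsilyloxy)longipinan-1-one | CC(C)(C)[Si](C)(C)O[C@@H]1C[C@@H](O[Si](C)(C)C(C)(C)C)[C@]2(C)[C@@H]3[C@@H]([C@H]2C(=O)C[C@H]3C)C1(C)C | intermediate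
23 | 7,9-dihydroxylongipinan-1-one | O[C@@H]1C[C@@H](O)[C@]2(C)[C@@H]3[C@@H]([C@H]2C(=O)C[C@H]3C)C1(C)C | intermediate
24 | angelic acid, (Z)-2-methylbut-2-enoic acid | C/C=C(/C)C(O)=O | starting material
25 | 7,9-bis(angeloyloxy)longipinan-1-one | C/C=C(/C)C(=O)O[C@@H]1C[C@@H](OC(=O)/C(C)=C\C)[C@]2(C)[C@@H]3[C@@H]([C@H]2C(=O)C[C@H]3C)C1(C)C | target

**Summary**

Total step count: 16. Longest linear sequence: 15 steps (steps 1, 2 and 4 to 16; step 3 prepares the annulation partner).

Steps most likely to fail:

- **Step 4.** The α-keto radical may be reduced before it adds to the bicyclobutane, the cyclobutyl radical may be quenched before the 7-endo closure, or the attack may lose its rear-side specificity. The fallback sets out from 5 and separates the events into two known radical operations. Triethylborane/air-initiated bromine-atom-transfer addition of 8 across the central bond should give the tertiary cyclobutyl bromide F1. Slow addition of Bu3SnH with AIBN in hot benzene should then effect the 7-endo cyclisation onto the β-ethoxy enone, coming back to the route at 9.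
- **Step 2.** The copper catalyst may open the cyclopropene to a vinyl carbenoid (furan or diene formation), or the diazo ester may dimerise instead of cyclopropanating. The fallback sets out from 3 and avoids metals: uncatalysed 1,3-dipolar cycloaddition of 4 to the strained double bond should give the 1-pyrazoline F2. Low-temperature photolysis (350 nm) should then extrude dinitrogen and close the bicyclobutane, coming back at 5.
- **Step 13.** The carbenoid may undergo Wolff rearrangement or insert into the C10 methyl group, or the vinyl group may react through the wrong rotamer, giving poor facial selectivity at C3. The fallback sets out from 20 and replaces the carbene by a radical. Treatment with HBr should give the bromomethyl ketone F3. Slow addition of Bu3SnH with AIBN should then bring about 6-exo-trig cyclisation of the α-keto radical onto the vinyl group, with reduction of the primary radical, coming back at 22 without the cyclopropane stage.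

Further compounds
F1 | step 4 | 3-tert-butyl 1-ethyl 2-bromo-4-[(E)-5-ethoxy-2-methyl-3-oxopent-4-en-2-yl]-2-methylcyclobutane-1,3-dicarboxylate (bromine-bearing centre as a mixture) | CCO/C=C/C(=O)C(C)(C)[C@H]1[C@H](C(=O)OCC)C(C)(Br)[C@@H]1C(=O)OC(C)(C)C
F2 | step 2 | 4-tert-butyl 6-ethyl 1-methyl-2,3-diazabicyclo[3.1.0]hex-2-ene-4,6-dicarboxylate | CCOC(=O)[C@@H]1[C@@]2(C)N=N[C@H](C(=O)OC(C)(C)C)[C@@H]12
F3 | step 13 | 2-bromo-1-[2,4-bis(tert-butyldimethylsilyloxy)-1,5,5-trimethyl-8-vinylbicyclo[4.1.1]octan-7-yl]ethan-1-one | CC(C)(C)[Si](C)(C)O[C@@H]1C[C@@H](O[Si](C)(C)C(C)(C)C)[C@]2(C)[C@@H](C=C)[C@@H]([C@H]2C(=O)CBr)C1(C)C
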